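**Retrosynthetic overview**

1. The target is the all-(−)-epicatechin tetramer EC-(4β→6)-EC-(4β→8)-EC-(4β→6)-EC (units A–D). No ring is built: all four flavan ring systems come intact from (−)-epicatechin.
2. Cut the central C4(B)–C8(C) bond. Both halves are then the same halogenated (4β→6) dimer 6 (upper unit 8-iodo, lower unit 8-bromo).
3. Key step: both carbons are electrophilic in the fragments (C4–OR next to the C3 carbinol, and C8–I). C8 is polarity-reversed (I → Mg → Zn, an aryl carbanion equivalent) and captures the C4 cation anti to the 3-OH.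
4. Dimer 6 comes from Friedel–Crafts union of an 8-iodo-4β-alkoxy electrophile with the 8-bromo nucleophile (only C6 free). Iodine is first a cap, then the metalation handle; bromine blocks C8.
5. One final hydrogenolysis removes sixteen benzyl groups and three halogens.

Assumption: (−)-epicatechin is bought as the natural (2R,3R) enantiomer, and the C3 hydroxyls stay unprotected throughout.

**Route**

Step 1
Reactants: 1 (−)-epicatechin
Product: 2 5,7,3′,4′-tetra-O-benzyl-(−)-epicatechin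
Conditions: BnBr (4.4 equiv), K2CO3, DMF, 0 °C → rt
Reagents that add atoms: benzyl bromide BrCc1ccccc1
Why: Williamson ether synthesis; K2CO3 ionises only the four phenols, so the C3 secondary alcohol stays free and no stereocentre is touched.

Step 2
Reactants: 2 5,7,3′,4′-tetra-O-benzyl-(−)-epicatechin
Product: 3 8-bromo-5,7,3′,4′-tetra-O-benzyl-(−)-epicatechin
Conditions: NBS (1.0 equiv), CH2Cl2, −78 °C → rt
Reagents that add atoms: N-bromosuccinimide O=C1CCC(=O)N1Br
Why: Electrophilic aromatic bromination; C8, between the ring oxygen and the 7-benzyloxy group, is the most nucleophilic position of ring A, and no stereocentre is touched.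

Step 3
Reactants: 2 5,7,3′,4′-tetra-O-benzyl-(−)-epicatechin
Product: 5 8-iodo-4β-(2-ethoxyethoxy)-5,7,3′,4′-tetra-O-benzyl-(−)-epicatechin, via 8-iodo tetrabenzyl ether 4 (not isolated)
Conditions: NIS (1.05 equiv), CH2Cl2, 0 °C → rt; then HOCH2CH2OEt (5 equiv), DDQ (2 equiv), rt
Reagents that add atoms: N-iodosuccinimide O=C1CCC(=O)N1I; 2-ethoxyethanol CCOCCO
Why: Electrophilic aromatic iodination at C8, then DDQ benzylic oxidation (hydride abstraction at C4); the alcohol captures the ring-A-stabilised cation anti to the axial 3α-hydroxyl, which sets C4 as the 4β ether (3,4-trans).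

Step 4
Reactants: 5 8-iodo-4β-(2-ethoxyethoxy)-5,7,3′,4′-tetra-O-benzyl-(−)-epicatechin; 3 8-bromo-5,7,3′,4′-tetra-O-benzyl-(−)-epicatechin (3 equiv, excess recovered)
Product: 6 8-iodo-5,7,3′,4′-tetra-O-benzylepicatechin-(4β→6)-8-bromo-5,7,3′,4′-tetra-O-benzylepicatechin
Conditions: TMSOTf (0.5 equiv), CH2Cl2, −78 °C; NaHCO3 quench
Reagents that add atoms: none
Why: Lewis-acid Friedel–Crafts alkylation (SN1); TMSOTf ionises the C4 ether of 5, the bromine on 3 leaves only C6 free, the iodine keeps 5 from alkylating itself at C8, and the arene enters anti to the axial 3α-hydroxyl so the new C4 centre is 4β (3,4-trans).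

Step 5
Reactants: 6 8-iodo-5,7,3′,4′-tetra-O-benzylepicatechin-(4β→6)-8-bromo-5,7,3′,4′-tetra-O-benzylepicatechin
Product: 7 8-iodo-5,7,3′,4′-tetra-O-benzylepicatechin-(4β→6)-8-bromo-4β-(2-ethoxyethoxy)-5,7,3′,4′-tetra-O-benzylepicatechin
Conditions: DDQ (2 equiv), HOCH2CH2OEt (10 equiv), CH2Cl2, rt
Reagents that add atoms: 2-ethoxyethanol CCOCCO
Why: DDQ benzylic oxidation at the only benzylic CH2 of 6 (C4 of the lower unit), the tertiary C4–H of the upper unit being shielded by two ortho-disubstituted rings; the alcohol adds anti to the 3α-hydroxyl to give the 4β ether.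

Step 6
Reactants: 6 8-iodo-5,7,3′,4′-tetra-O-benzylepicatechin-(4β→6)-8-bromo-5,7,3′,4′-tetra-O-benzylepicatechin (1.3 equiv); 7 8-iodo-5,7,3′,4′-tetra-O-benzylepicatechin-(4β→6)-8-bromo-4β-(2-ethoxyethoxy)-5,7,3′,4′-tetra-O-benzylepicatechin
Product: 10 hexadeca-O-benzyl [8-iodoepicatechin]-(4β→6)-[8-bromoepicatechin]-(4β→8)-[epicatechin]-(4β→6)-[8-bromoepicatechin], via aryl-magnesium dimer 8 (not isolated), via aryl-zinc dimer 9 (not isolated)
Conditions: 6, iPrMgCl·LiCl (3.1 equiv), THF, −20 °C; ZnCl2 (1.2 equiv); then 7, BF3·OEt2 (promoter), CH2Cl2, −78 → −30 °C; aq. NH4Cl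
Reagents that add atoms: none
Why: Proposed new method: iodine–magnesium exchange (after deprotonation of the two hydroxyls) turns C8 of the upper unit of 6, an electrophilic C–I carbon, into an aryl carbanion equivalent, Mg→Zn transmetalation tempers it, and the arylzinc captures at its ipso carbon the C4 benzylic cation that BF3 releases from the 2-ethoxyethyl ether of 7 (SN1-type arylation; closest known reactions are the catalyst-free coupling of arylzinc reagents with benzylic and glycosyl halides through carbocations and the Lewis-acid Friedel–Crafts interflavan coupling), the arene entering anti to the axial 3α-oxygen so that C4 of unit B is set 4β (3,4-trans) and the linkage is fixed at C8 by the position of the metal; any arylzinc that is protonated gives the C8–H arene, which alkylates at the same carbon, and the C3 carbinols are never taken to the ketone level because a 4-aryl-flavan-3-one is reduced anti to the new aryl group (3,4-cis).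

Step 7
Reactants: 10 hexadeca-O-benzyl [8-iodoepicatechin]-(4β→6)-[8-bromoepicatechin]-(4β→8)-[epicatechin]-(4β→6)-[8-bromoepicatechin]
Product: 11 epicatechin-(4β→6)-epicatechin-(4β→8)-epicatechin-(4β→6)-epicatechin (CNP0120618.1)
Conditions: H2 (1 atm), Pd(OH)2/C, Et3N, THF/MeOH/H2O, rt
Reagents that add atoms: none
Why: Catalytic hydrogenolysis of the sixteen benzyl ethers together with hydrodehalogenation of the C–I and the two C–Br bonds (Et3N takes up HI and HBr); the C2–O and C4–aryl bonds of the flavan units survive these mild conditions and no stereocentre is affected.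

**Compound list**

1 | (−)-epicatechin, (2R,3R), 2α-aryl, 3α-OH | Oc1cc(O)c2c(c1)O[C@H](c1ccc(O)c(O)c1)[C@H](O)C2 | starting material

2 | 5,7,3′,4′-tetra-O-benzyl-(−)-epicatechin | O(Cc9ccccc9)c%11cc(OCc9ccccc9)c%12c(c%11)O[C@H](c8ccc(OCc9ccccc9)c(OCc9ccccc9)c8)[C@H](O)C%12 | intermediate

3 | 8-bromo-5,7,3′,4′-tetra-O-benzyl-(−)-epicatechin | O(Cc9ccccc9)c%11cc(OCc9ccccc9)c%12c(c%11Br)O[C@H](c8ccc(OCc9ccccc9)c(OCc9ccccc9)c8)[C@H](O)C%12 | intermediate

4 | 8-iodo-5,7,3′,4′-tetra-O-benzyl-(−)-epicatechin (not isolated) | O(Cc9ccccc9)c%11cc(OCc9ccccc9)c%12c(c%11I)O[C@H](c8ccc(OCc9ccccc9)c(OCc9ccccc9)c8)[C@H](O)C%12 | intermediate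

5 | 8-iodo-4β-(2-ethoxyethoxy)-5,7,3′,4′-tetra-O-benzyl-(−)-epicatechin (2α-aryl, 3α-OH, 4β-OR) | O(Cc9ccccc9)c%11cc(OCc9ccccc9)c%12c(c%11I)O[C@H](c8ccc(OCc9ccccc9)c(OCc9ccccc9)c8)[C@H](O)[C@H]%12OCCOCC | intermediate

6 | 8-iodo-tetra-O-benzylepicatechin-(4β→6)-8-bromo-tetra-O-benzylepicatechin | O(Cc9ccccc9)c%11cc(OCc9ccccc9)c%12c(c%11I)O[C@H](c8ccc(OCc9ccccc9)c(OCc9ccccc9)c8)[C@H](O)[C@H]%12c%21c(OCc9ccccc9)c(Br)c%22c(c%21OCc9ccccc9)C[C@@H](O)[C@@H](c8ccc(OCc9ccccc9)c(OCc9ccccc9)c8)O%22 | intermediate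

7 | dimer 6 carrying a 4β-(2-ethoxyethoxy) group on C4 of the lower (8-bromo) unit | O(Cc9ccccc9)c%11cc(OCc9ccccc9)c%12c(c%11I)O[C@H](c8ccc(OCc9ccccc9)c(OCc9ccccc9)c8)[C@H](O)[C@H]%12c%21c(OCc9ccccc9)c(Br)c%22c(c%21OCc9ccccc9)[C@H](OCCOCC)[C@@H](O)[C@@H](c8ccc(OCc9ccccc9)c(OCc9ccccc9)c8)O%22 | intermediate

8 | aryl-magnesium dimer: 6 with C8–MgCl in place of C8–I and both hydroxyls as O–MgCl (not isolated) | O(Cc9ccccc9)c%11cc(OCc9ccccc9)c%12c(c%11[Mg]Cl)O[C@H](c8ccc(OCc9ccccc9)c(OCc9ccccc9)c8)[C@H](O[Mg]Cl)[C@H]%12c%21c(OCc9ccccc9)c(Br)c%22c(c%21OCc9ccccc9)C[C@@H](O[Mg]Cl)[C@@H](c8ccc(OCc9ccccc9)c(OCc9ccccc9)c8)O%22 | intermediate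

9 | aryl-zinc dimer: as 8 with C8–ZnCl (not isolated) | O(Cc9ccccc9)c%11cc(OCc9ccccc9)c%12c(c%11[Zn]Cl)O[C@H](c8ccc(OCc9ccccc9)c(OCc9ccccc9)c8)[C@H](O[Mg]Cl)[C@H]%12c%21c(OCc9ccccc9)c(Br)c%22c(c%21OCc9ccccc9)C[C@@H](O[Mg]Cl)[C@@H](c8ccc(OCc9ccccc9)c(OCc9ccccc9)c8)O%22 | intermediate

10 | protected tetramer: hexadeca-O-benzyl, iodine on C8 of unit A, bromine on C8 of units B and D, linkages A(4β→6)B(4β→8)C(4β→6)D | O(Cc9ccccc9)c%11cc(OCc9ccccc9)c%12c(c%11I)O[C@H](c8ccc(OCc9ccccc9)c(OCc9ccccc9)c8)[C@H](O)[C@H]%12c%21c(OCc9ccccc9)c(Br)c%22c(c%21OCc9ccccc9)[C@H](c%31c(OCc9ccccc9)cc(OCc9ccccc9)c%32c%31O[C@H](c8ccc(OCc9ccccc9)c(OCc9ccccc9)c8)[C@H](O)[C@H]%32c%41c(OCc9ccccc9)c(Br)c%42c(c%41OCc9ccccc9)C[C@@H](O)[C@@H](c8ccc(OCc9ccccc9)c(OCc9ccccc9)c8)O%42)[C@@H](O)[C@@H](c8ccc(OCc9ccccc9)c(OCc9ccccc9)c8)O%22 | intermediate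

11 | epicatechin-(4β→6)-epicatechin-(4β→8)-epicatechin-(4β→6)-epicatechin (CNP0120618.1) | Oc1cc(O)c2c(c1)O[C@H](c1ccc(O)c(O)c1)[C@H](O)[C@H]2c1c(O)cc2c(c1O)[C@H](c1c(O)cc(O)c3c1O[C@H](c1ccc(O)c(O)c1)[C@H](O)[C@H]3c1c(O)cc3c(c1O)C[C@@H](O)[C@@H](c1ccc(O)c(O)c1)O3)[C@@H](O)[C@@H](c1ccc(O)c(O)c1)O2 | target

**Step count and risks**

Total steps: 7. Longest linear sequence: 6 (steps 1, 3, 4, 5, 6, 7; compounds 1 → 2 → 5 → 6 → 7 → 10 → 11).

The three steps most likely to fail are step 6, step 5 and step 4.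

Step 6 is the least precedented: the hindered arylzinc 9 may be protonated before it captures the cation, or the ipso capture may be slow next to two ortho oxygens. The fallback sets out from 6 and replaces the metalated nucleophile by the neutral arene. Treating 6 with iPrMgCl·LiCl in THF at −20 °C and quenching with methanol gives the deiodinated dimer 5,7,3′,4′-tetra-O-benzylepicatechin-(4β→6)-8-bromo-5,7,3′,4′-tetra-O-benzylepicatechin F1. F1 then undergoes TMSOTf-catalysed Friedel–Crafts alkylation with 7 at C8–H of its upper unit (CH2Cl2, −78 °C) and comes back to the route at 10.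

Step 5 may fail because DDQ can also abstract the tertiary, doubly benzylic C4–H of the upper unit. The fallback sets out from 3 and puts the C4 leaving group on the lower unit before the dimer is made, as a thioether that the silyl triflate does not ionise. DDQ and 2-ethoxyethanol convert 3 into 8-bromo-4β-(2-ethoxyethoxy)-5,7,3′,4′-tetra-O-benzylepicatechin F2. 4-Methylbenzenethiol and BF3·OEt2 at −78 °C exchange the ether for sulfur and give 8-bromo-4β-(4-methylphenylthio)-5,7,3′,4′-tetra-O-benzylepicatechin F3. TMSOTf coupling of 5 with F3 at C6 gives the dimer thioether 8-iodo-tetra-O-benzylepicatechin-(4β→6)-8-bromo-4β-(4-methylphenylthio)-tetra-O-benzylepicatechin F4. AgOTf with 2-ethoxyethanol then swaps sulfur for the ether and comes back to the route at 7.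

Step 4 may fail because the electron-rich C8–I of 5 can lose iodine under the acidic silyl triflate, after which 5 alkylates itself. The fallback sets out from 5 and changes to a sulfur donor activated by a thiophilic silver salt under buffered conditions. 4-Methylbenzenethiol and BF3·OEt2 at −78 °C give 8-iodo-4β-(4-methylphenylthio)-5,7,3′,4′-tetra-O-benzylepicatechin F5. AgBF4 with 2,6-di-tert-butylpyridine in THF at 0 °C then couples F5 with 3 at C6 and comes back to the route at 6.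

**Further compounds**

F1 | step 6 | 5,7,3′,4′-tetra-O-benzylepicatechin-(4β→6)-8-bromo-5,7,3′,4′-tetra-O-benzylepicatechin | O(Cc9ccccc9)c%11cc(OCc9ccccc9)c%12c(c%11)O[C@H](c8ccc(OCc9ccccc9)c(OCc9ccccc9)c8)[C@H](O)[C@H]%12c%21c(OCc9ccccc9)c(Br)c%22c(c%21OCc9ccccc9)C[C@@H](O)[C@@H](c8ccc(OCc9ccccc9)c(OCc9ccccc9)c8)O%22
F2 | step 5 | 8-bromo-4β-(2-ethoxyethoxy)-5,7,3′,4′-tetra-O-benzylepicatechin | O(Cc9ccccc9)c%11cc(OCc9ccccc9)c%12c(c%11Br)O[C@H](c8ccc(OCc9ccccc9)c(OCc9ccccc9)c8)[C@H](O)[C@H]%12OCCOCC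
F3 | step 5 | 8-bromo-4β-(4-methylphenylthio)-5,7,3′,4′-tetra-O-benzylepicatechin | O(Cc9ccccc9)c%11cc(OCc9ccccc9)c%12c(c%11Br)O[C@H](c8ccc(OCc9ccccc9)c(OCc9ccccc9)c8)[C@H](O)[C@H]%12Sc7ccc(C)cc7
F4 | step 5 | 8-iodo-tetra-O-benzylepicatechin-(4β→6)-8-bromo-4β-(4-methylphenylthio)-tetra-O-benzylepicatechin | O(Cc9ccccc9)c%11cc(OCc9ccccc9)c%12c(c%11I)O[C@H](c8ccc(OCc9ccccc9)c(OCc9ccccc9)c8)[C@H](O)[C@H]%12c%21c(OCc9ccccc9)c(Br)c%22c(c%21OCc9ccccc9)[C@H](Sc7ccc(C)cc7)[C@@H](O)[C@@H](c8ccc(OCc9ccccc9)c(OCc9ccccc9)c8)O%22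
F5 | step 4 | 8-iodo-4β-(4-methylphenylthio)-5,7,3′,4′-tetra-O-benzylepicatechin | O(Cc9ccccc9)c%11cc(OCc9ccccc9)c%12c(c%11I)O[C@H](c8ccc(OCc9ccccc9)c(OCc9ccccc9)c8)[C@H](O)[C@H]%12Sc7ccc(C)cc7
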